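## Analysis of the target

The target 21 is a biisoflavone without any stereocentre: a 7-hydroxy-3-(4-hydroxyphenyl)chromen-4-one half (unit D, rings A(D), B(D), C(D)) and a 5,7-dihydroxy-3-(4-hydroxyphenyl)chromen-4-one half (unit G, rings A(G), B(G), C(G)) are joined by a single biaryl bond from C8(D) to C3′(G) of ring B(G). This bond is flanked by O7 and O1 on ring A(D) and by the 4′-hydroxyl on ring B(G); the flanking groups are small oxygen substituents and the structure defines no axis configuration, so no atropisomer control is planned. The sensitive groups are five phenols, which are oxidation-prone when free and are therefore carried as ethers or introduced late, and two γ-pyranones, which add hydroxide at C2 and open, so strongly basic aqueous conditions are excluded once a pyranone exists. The real difficulty is positional: in a 7-oxygenated isoflavone C8 and C6 are both ortho to O7 and behave alike, so attaching ring B(G) to a finished unit D would give positional isomers, and the biaryl bond itself is tri-ortho-substituted and electron-rich on both sides. The strategy rests on the make-up of ring C(D): C4 is a lone carbonyl carbon between C4a of ring A(D) and C3, the C2=C3 bond with ring B(D) is a styryl unit at the oxidation level of an arylacetaldehyde enamine, and O1 is a phenolic oxygen ortho to C4a. Ring C(D) therefore divides into an ortho-iodophenol, carbon monoxide and an enamine, and what is left of ring A(D) is a resorcinol derivative whose aryl group sits on the carbon between the two oxygens, the one position that directed lithiation addresses without ambiguity. Ring B(G) with the carbon that becomes C3(G) is an arylacetic acid, the classical handle for building ring C(G) on a symmetric triphenol.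

## Retrosynthetic reasoning

21 ⇒ 20. The three O–CH3 bonds are cut last. Methyl ethers are the only protecting groups carried through the route because they survive the organozinc reagent, the palladium/CO step, hot aqueous acid and the Lewis-acidic closure of ring C(G). A boron trihalide removes all three in one operation without touching the pyranones.

20 ⇒ 17 + 18. Ring C(G) is opened at O1–C2 and C2–C3 (removing the one-carbon unit C2) and then at C4–C4a, which leads through the deoxybenzoin 19 to the arylacetic acid 17 and phloroglucinol 18. The cut is made here because 18 is symmetric: every ring position and both ortho hydroxyls are equivalent, so neither the acylation nor the ring closure has a regiochemical question. The hydroxyls of unit G need no protection, and these free phenols enter only after all organometallic chemistry is over. The forward reaction has to acylate 18 once and then insert one carbon between the activated methylene and an ortho hydroxyl.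

17 ⇒ 16. The acid is traced to its methyl ester. The ester is needed because a free carboxylic acid would quench the organozinc reagent and protonate the enamine. Its cleavage must be acid-mediated, since base would open ring C(D).

16 ⇒ 9 + 13 + 12 (key disconnection). Ring C(D) is cut at C4a–C4, C4–C3 and O1–C2. This gives the ortho-iodophenol 9, carbon monoxide 13 as the source of C4, and the enamine 12 as the source of C2, C3 and ring B(D). The cut is made here and not at the biaryl bond because the position of the pyranone on ring A(D) is then dictated by the iodine atom and by the one hydroxyl next to it, and the biaryl bond can be formed earlier on simple benzene derivatives. The forward reaction must carbonylate the C–I bond, acylate the enamine at its aryl-bearing carbon in preference to any oxygen or nitrogen nucleophile, and close the ring by exchange of the amine for the phenolic oxygen.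

9 ⇒ 8. The C–I bond is removed. In 8 the ring A(D) positions that are still open are the one ortho to the hydroxyl (para to the methoxy group) and the one ortho to the methoxy group (para to the hydroxyl). The first is wanted. It is favoured because the methoxy methyl group, pushed away from the neighbouring aryl ring, lies over the second position.

8 ⇒ 7 ⇒ 2 + 4. After the methoxymethyl group is taken off, the biaryl bond C8(D)–C3′(G) is cut. Ring A(D) becomes the aryllithium 5, formed from 2 at the carbon between the two oxygen substituents, and then the arylzinc chloride 6. Ring B(G) becomes the aryl bromide 4. The two oxygens of ring A(D) are differentiated from the outset, one as the methyl ether that stays until the end and one as the acetal that is unmasked to give O1. A symmetric 2-arylresorcinol would make the iodination unambiguous, but the later mono-methylation would have to choose the less hindered, less acidic hydroxyl over the more acidic one next to iodine, and that selectivity is harder to defend than the iodination of 8.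

2 ⇒ 1, 4 ⇒ 3, 12 ⇒ 10 + 11. These are functional-group operations on commercial materials: acetal protection of 3-methoxyphenol 1, esterification of the bromo acid 3, and condensation of the aldehyde 10 with morpholine 11.

## Alternatives that were turned down

Alternative 1: Ring A(D) itself is taken apart at C8a–C8, C7–C6 and C8a–C4a, leaving the aryl–C8 bond intact. In the forward direction cyclobut-2-en-1-one A3 is heated with the aryl siloxyalkyne A2; ring opening to a vinylketene, [2+2] addition to the alkyne, a second ring opening and a six-electron electrocyclisation would give the resorcinol monosilyl ether A1 with the aryl group between the two oxygens. In its favour, the 1,2,3-substitution pattern and the differentiation of the two oxygens (one free, one silylated) follow from the mechanism. On this point it is stronger than the chosen route, which depends on a regioselective iodination in step 5. Against it, A2 is an ynol silyl ether that needs an ester homologation and a silylation, A3 is volatile and polymerises readily, and the cascade delivers only a 2-arylresorcinol, a structure that steps 1 to 4 reach from 1 and 3 by lithiation and cross-coupling. After A1 neither pyranone exists, the bromide has still to be turned into the acetic acid arm, and C4 has still to be placed ortho to the free hydroxyl. The pericyclic step is thus spent on a benzene ring, whereas the chosen strategy takes ring A(D) from a commercial phenol and uses its key step to form three bonds of ring C(D).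

Alternative 2: The biaryl bond C8(D)–C3′(G) is cut between two complete isoflavones. In the forward direction the bis(aryloxy)silane A5, in which O7(D) and O4′(G) are tied by a di-tert-butylsilyl group and C3′(G) carries bromine, would undergo palladium-catalysed intramolecular C–H arylation to the bridged biaryl A4 with a seven-membered dioxasilepine ring; removal of silicon and the methyl groups would follow. In its favour is maximal convergence: both halves come from established isoflavone chemistry and are joined last, and if the arylation went cleanly to C8 this route would be shorter than the chosen one. Against it, the tether from O7(D) reaches C8 and C6 through rings of the same size, so the bridge does not decide between them. C6 is the less hindered C–H bond, since C8 lies between O7 and O1, and C2–H of either chromone is a further site for metalation. An unsymmetrical diaryloxysilane on a hindered silicon is hard to assemble selectively and is labile towards the basic additives of C–H arylation, and closure through an eight-membered palladacycle is slow enough for hydrodebromination to compete. The chosen route gives up convergence at the biaryl stage but fixes the attachment at C8 by the lithiation of step 3, where no positional isomer can form.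

Alternative 3: Ring B(G) is taken apart at C5′–C6′ and C2′–C1′ and built on a finished unit D. In the forward direction the 2-silyloxydiene A7, bonded through its C3 to C8(D), would add but-3-yn-2-one A8 in a thermal [4+2] cycloaddition to give the cyclohexa-1,4-diene A6 with the acetyl group para to the silyloxy carbon. Dehydrogenation, conversion of the acetyl group into the arylacetic acid and closure of ring C(G) would follow. In its favour, cycloadditions of 2-silyloxydienes with acetylenic ketones are well established and their regiochemistry is predictable; here the alternative is stronger than the chosen key step, which is untested. Against it, A7 must come from a C8-acylated unit D, so either the C8 against C6 question returns or unit D must itself be built from a pre-functionalised resorcinol. After A6 the route still needs an oxidation to the arene, a conversion of acetyl into CH2CO2H under conditions that are harsh for ring C(D), and the same closure of ring C(G). The ring it builds is commercially available with its acetic acid arm as 3. The chosen route buys that ring, keeps three short branches, and confines the unprecedented chemistry to one step backed by a classical bypass.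

Key step: step 7

Remark: the enaminone 15 is a push-pull alkene whose C=C geometry equilibrates under the conditions; no geometry is assigned and none is needed for ring closure.

## Route

Step 1
Reactants: 1 3-methoxyphenol
Product: 2 1-methoxy-3-(methoxymethoxy)benzene
Conditions: MOMCl, iPr2NEt, CH2Cl2, 0 °C → rt
Reagents that add atoms: chloromethyl methyl ether, SMILES COCCl
Why: O-alkylation of the phenol by the reactive chloromethyl ether; the acetal ether is the stronger ortho-director needed in step 3 and is removed by acid that leaves the aryl methyl ethers and the methyl ester alone.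

Step 2
Reactants: 3 2-(3-bromo-4-methoxyphenyl)acetic acid
Product: 4 methyl 2-(3-bromo-4-methoxyphenyl)acetate
Conditions: MeOH, H2SO4 (cat.), reflux
Reagents that add atoms: methanol, SMILES CO
Why: Fischer esterification; the ester removes the acidic proton that would quench the organozinc reagent of step 3 and the enamine of step 7.

Step 3
Reactants: 2 1-methoxy-3-(methoxymethoxy)benzene; 4 methyl 2-(3-bromo-4-methoxyphenyl)acetate
Product: 7 methyl 2-[4-methoxy-3-[2-methoxy-6-(methoxymethoxy)phenyl]phenyl]acetate, via aryllithium 5 (not isolated), via arylzinc chloride 6 (not isolated)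
Conditions: n-BuLi, THF, 0 °C → rt; ZnCl2, THF, 0 °C → rt; then 4, Pd(OAc)2 (2 mol %), SPhos (4 mol %), THF, 60 °C
Reagents that add atoms: none
Why: Directed ortho-lithiation should take place at the carbon flanked by both oxygen substituents, transmetalation to zinc gives a reagent that tolerates the ester, and Negishi coupling with a dialkylbiarylphosphine ligand joins the tri-ortho-substituted biaryl; this fixes the aryl group on the carbon that becomes C8(D).

Step 4
Reactants: 7 methyl 2-[4-methoxy-3-[2-methoxy-6-(methoxymethoxy)phenyl]phenyl]acetate
Product: 8 methyl 2-[3-(2-hydroxy-6-methoxyphenyl)-4-methoxyphenyl]acetate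
Conditions: HCl (conc., cat.), MeOH, 50 °C
Reagents that add atoms: none
Why: Acid-catalysed acetal cleavage by transacetalisation to the solvent; methanol keeps the methyl ester unchanged and the aryl methyl ethers are inert.

Step 5
Reactants: 8 methyl 2-[3-(2-hydroxy-6-methoxyphenyl)-4-methoxyphenyl]acetate
Product: 9 methyl 2-[3-(2-hydroxy-3-iodo-6-methoxyphenyl)-4-methoxyphenyl]acetate
Conditions: I2 (1.05 equiv), NaHCO3, THF/H2O, 0 °C → rt
Reagents that add atoms: iodine, SMILES II
Why: Electrophilic aromatic iodination of a phenol; the position ortho to the hydroxyl and para to the methoxy group is expected to react, as is usual for resorcinol monomethyl ethers under these conditions, and the other activated position is screened by the methoxy methyl group that the neighbouring aryl ring turns towards it; the less activated anisole ring should not react with I2.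

Step 6
Reactants: 10 2-(4-methoxyphenyl)acetaldehyde; 11 morpholine
Product: 12 4-[(E)-2-(4-methoxyphenyl)ethenyl]morpholine
Conditions: 4 Å molecular sieves, toluene, 0 °C → rt
Reagents that add atoms: none
Why: Enamine formation from a secondary amine and an enolisable aldehyde; conjugation with the aryl ring should drive the condensation to the (E)-styryl amine under thermodynamic control.

Step 7
Reactants: 9 methyl 2-[3-(2-hydroxy-3-iodo-6-methoxyphenyl)-4-methoxyphenyl]acetate; 12 4-[(E)-2-(4-methoxyphenyl)ethenyl]morpholine; 13 carbon monoxide
Product: 16 methyl 2-[4-methoxy-3-[7-methoxy-3-(4-methoxyphenyl)-4-oxo-4H-chromen-8-yl]phenyl]acetate, via aroyl iodide 14 (not isolated), via enaminone 15 (not isolated)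
Conditions: Pd(OAc)2 (5 mol %), P(tBu)3·HBF4 (12 mol %), CO (4 atm), iPr2NEt (2.5 equiv), 12 (2.5 equiv), 1,4-dioxane, 80 °C; then vent CO, AcOH, 60 °C
Reagents that add atoms: none
Why: Proposed new method: zerovalent palladium, formed from Pd(OAc)2 and the phosphine, should add oxidatively to the C–I bond at the future C4a and insert CO to give an aroylpalladium iodide, from which the bulky phosphine allows reversible reductive elimination to the aroyl iodide 14. The enamine 12 attacks this acyl electrophile with its aryl-bearing carbon (future C3), and iPr2NEt takes the proton from the resulting iminium ion, so that C4a–C4 and C4–C3 are formed and the α-aryl enaminone 15 results. On acidification the C8a hydroxyl adds to the aminomethylene carbon in a 6-endo-trig conjugate addition and morpholine is expelled, which forms O1–C2 and closes ring C(D) directly at the isoflavone oxidation level. The closest known reaction types are the palladium-catalysed carbonylative annulation of 2-iodophenols with terminal alkynes to chromones, the carbonylative generation of aroyl halides that acylate π-nucleophiles, the Stork acylation of enamines and the acid-induced closure of 2-hydroxyaryl enaminones to chromones. No stereocentre is formed. The step needs C-acylation of the enamine to win over O-acylation of the phenol and over capture of the acylpalladium by an amine; the tertiary enamine has no N–H, it is used in excess, the hydroxyl is crowded between iodine and a twisted aryl ring, and morpholine is set free only in the acidic stage after CO has been vented. The place of the new ring is fixed by the iodine atom, and only the hydroxyl ortho to it can reach C2.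

Step 8
Reactants: 16 methyl 2-[4-methoxy-3-[7-methoxy-3-(4-methoxyphenyl)-4-oxo-4H-chromen-8-yl]phenyl]acetate
Product: 17 2-[4-methoxy-3-[7-methoxy-3-(4-methoxyphenyl)-4-oxo-4H-chromen-8-yl]phenyl]acetic acid
Conditions: 6 M HCl, 1,4-dioxane, 90 °C
Reagents that add atoms: water, SMILES O
Why: Acid-catalysed ester hydrolysis by acyl-oxygen cleavage; acid is used because hydroxide would add to C2 and open ring C(D), whereas the chromone and the aryl methyl ethers are stable to hot aqueous acid.

Step 9
Reactants: 17 2-[4-methoxy-3-[7-methoxy-3-(4-methoxyphenyl)-4-oxo-4H-chromen-8-yl]phenyl]acetic acid; 18 phloroglucinol (benzene-1,3,5-triol)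
Product: 20 8-[5-(5,7-dihydroxy-4-oxo-4H-chromen-3-yl)-2-methoxyphenyl]-7-methoxy-3-(4-methoxyphenyl)-4H-chromen-4-one, via deoxybenzoin 19 (not isolated)
Conditions: BF3·OEt2, 85 °C; then DMF, MsCl, 70 °C; aq. NaOAc
Reagents that add atoms: N,N-dimethylformamide, SMILES CN(C)C=O
Why: Friedel–Crafts acylation of the symmetric, highly nucleophilic triphenol by the BF3-activated acid should give the deoxybenzoin 19 as its boron chelate; the Vilsmeier-type reagent from DMF and MsCl then formylates the activated methylene and an ortho hydroxyl closes ring C(G) with loss of dimethylamine. The two ortho hydroxyls are equivalent, so only one isoflavone can form.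

Step 10
Reactants: 20 8-[5-(5,7-dihydroxy-4-oxo-4H-chromen-3-yl)-2-methoxyphenyl]-7-methoxy-3-(4-methoxyphenyl)-4H-chromen-4-one
Product: 21 8-[5-(5,7-dihydroxy-4-oxo-4H-chromen-3-yl)-2-hydroxyphenyl]-7-hydroxy-3-(4-hydroxyphenyl)-4H-chromen-4-one
Conditions: BBr3 (10 equiv), CH2Cl2, −78 °C → rt; then MeOH/H2O
Reagents that add atoms: none
Why: Lewis-acid cleavage of aryl methyl ethers, in which bromide attacks the methyl group of each boron-bound ether; the pyranones and the biaryl bond are inert, and the three methyl ethers should be removed together.

## Compound list

1 | 3-methoxyphenol | COc1cccc(O)c1 | starting material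
2 | 1-methoxy-3-(methoxymethoxy)benzene | COCOc1cccc(OC)c1 | intermediate
3 | 2-(3-bromo-4-methoxyphenyl)acetic acid | COc1ccc(CC(=O)O)cc1Br | starting material
4 | methyl 2-(3-bromo-4-methoxyphenyl)acetate | COC(=O)Cc1ccc(OC)c(Br)c1 | intermediate
5 | [2-methoxy-6-(methoxymethoxy)phenyl]lithium | [Li]c1c(OC)cccc1OCOC | intermediate (not isolated)
6 | chloro[2-methoxy-6-(methoxymethoxy)phenyl]zinc | Cl[Zn]c1c(OC)cccc1OCOC | intermediate (not isolated)
7 | methyl 2-[4-methoxy-3-[2-methoxy-6-(methoxymethoxy)phenyl]phenyl]acetate | COC(=O)Cc1ccc(OC)c(-c2c(OC)cccc2OCOC)c1 | intermediate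
8 | methyl 2-[3-(2-hydroxy-6-methoxyphenyl)-4-methoxyphenyl]acetate | COC(=O)Cc1ccc(OC)c(-c2c(OC)cccc2O)c1 | intermediate
9 | methyl 2-[3-(2-hydroxy-3-iodo-6-methoxyphenyl)-4-methoxyphenyl]acetate | COC(=O)Cc1ccc(OC)c(-c2c(OC)ccc(I)c2O)c1 | intermediate
10 | 2-(4-methoxyphenyl)acetaldehyde | COc1ccc(CC=O)cc1 | starting material
11 | morpholine | C1COCCN1 | starting material
12 | 4-[(E)-2-(4-methoxyphenyl)ethenyl]morpholine | COc1ccc(/C=C/N2CCOCC2)cc1 | intermediate
13 | carbon monoxide | [C-]#[O+] | starting material
14 | methyl 2-[3-(3-carbonoiodidoyl-2-hydroxy-6-methoxyphenyl)-4-methoxyphenyl]acetate (aroyl iodide) | COC(=O)Cc1ccc(OC)c(-c2c(OC)ccc(C(I)=O)c2O)c1 | intermediate (not isolated)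
15 | methyl 2-[3-[2-hydroxy-6-methoxy-3-[2-(4-methoxyphenyl)-3-(morpholin-4-yl)prop-2-enoyl]phenyl]-4-methoxyphenyl]acetate (enaminone, C=C geometry not fixed) | COC(=O)Cc1ccc(OC)c(-c2c(OC)ccc(C(=O)C(=CN3CCOCC3)c3ccc(OC)cc3)c2O)c1 | intermediate (not isolated)
16 | methyl 2-[4-methoxy-3-[7-methoxy-3-(4-methoxyphenyl)-4-oxo-4H-chromen-8-yl]phenyl]acetate | COC(=O)Cc1ccc(OC)c(-c2c(OC)ccc3c(=O)c(-c4ccc(OC)cc4)coc23)c1 | intermediate
17 | 2-[4-methoxy-3-[7-methoxy-3-(4-methoxyphenyl)-4-oxo-4H-chromen-8-yl]phenyl]acetic acid | OC(=O)Cc1ccc(OC)c(-c2c(OC)ccc3c(=O)c(-c4ccc(OC)cc4)coc23)c1 | intermediate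
18 | phloroglucinol (benzene-1,3,5-triol) | Oc1cc(O)cc(O)c1 | starting material
19 | 2-[4-methoxy-3-[7-methoxy-3-(4-methoxyphenyl)-4-oxo-4H-chromen-8-yl]phenyl]-1-(2,4,6-trihydroxyphenyl)ethan-1-one (deoxybenzoin) | O=C(Cc1ccc(OC)c(-c2c(OC)ccc3c(=O)c(-c4ccc(OC)cc4)coc23)c1)c1c(O)cc(O)cc1O | intermediate (not isolated)
20 | 8-[5-(5,7-dihydroxy-4-oxo-4H-chromen-3-yl)-2-methoxyphenyl]-7-methoxy-3-(4-methoxyphenyl)-4H-chromen-4-one | COc1ccc(-c2coc3cc(O)cc(O)c3c2=O)cc1-c1c(OC)ccc2c(=O)c(-c3ccc(OC)cc3)coc12 | intermediate
21 | 8-[5-(5,7-dihydroxy-4-oxo-4H-chromen-3-yl)-2-hydroxyphenyl]-7-hydroxy-3-(4-hydroxyphenyl)-4H-chromen-4-one | O=c1c(-c2ccc(O)cc2)coc2c(-c3cc(-c4coc5cc(O)cc(O)c5c4=O)ccc3O)c(O)ccc12 | target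

## Step count and risk

Total step count: 10. Longest linear sequence: 8 steps (steps 1, 3, 4, 5, 7, 8, 9 and 10 from 1; equally steps 2, 3, 4, 5, 7, 8, 9 and 10 from 3).

Step 7 (key step, proposed new method). The most likely failure is capture of the acylpalladium or aroyl iodide by a heteroatom nucleophile instead of the enamine carbon: intermolecular O-acylation by the phenol of a second molecule, or amide formation if ring closure and release of morpholine begin while CO is still present. Direct arylation of the enamine without CO insertion and protonation or hydrolysis of the enamine by the phenol and adventitious water are further ways to lose material. The fallback uses known chemistry, sets out from 8 and comes back at 16. Phenol 8 is acylated ortho to its hydroxyl with 4-methoxyphenylacetic acid F1 in BF3·OEt2 at 85 °C (Friedel–Crafts acylation directed by the boron chelate) to give the deoxybenzoin methyl 2-[3-[2-hydroxy-6-methoxy-3-[2-(4-methoxyphenyl)acetyl]phenyl]-4-methoxyphenyl]acetate F2. F2 is then closed with DMF and MsCl in BF3·OEt2 at 70 °C to 16. The boron-chelated ketone methylene should react before the ester methylene.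

Step 5. The iodination may go to the other activated position of ring A(D) (para to the hydroxyl, ortho to the methoxy group) or proceed to double iodination, because both open positions are activated by two oxygens. The fallback sets out from 4 and comes back at 9, and makes the iodination unambiguous by symmetry. 1,3-Bis(methoxymethoxy)benzene F3 is lithiated between its two acetal oxygens to [2,6-bis(methoxymethoxy)phenyl]lithium F4 and transmetalated to chloro[2,6-bis(methoxymethoxy)phenyl]zinc F5. F5 is coupled with 4 under the conditions of step 3 to methyl 2-[3-[2,6-bis(methoxymethoxy)phenyl]-4-methoxyphenyl]acetate F6. HCl in MeOH gives methyl 2-[3-(2,6-dihydroxyphenyl)-4-methoxyphenyl]acetate F7, whose two open ortho positions are equivalent. One equivalent of N-iodosuccinimide in MeCN at 0 °C gives methyl 2-[3-(2,6-dihydroxy-3-iodophenyl)-4-methoxyphenyl]acetate F8. With both phenols ionised by excess Cs2CO3 in DMF at 0 °C, one equivalent of MeI should alkylate the more basic and less hindered phenoxide, remote from iodine, to give 9.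

Step 3. Transmetalation from lithium to zinc may be incomplete, so that residual aryllithium adds to the ester. Transfer of the doubly ortho-substituted aryl group from zinc to palladium may also be slow, so that protodemetalation and homocoupling compete. The fallback reverses the polarity of the coupling; it sets out from 2 and 4 and comes back at 7. The aryllithium 5 made from 2 is quenched with I2 to 2-iodo-1-methoxy-3-(methoxymethoxy)benzene F9. Bromide 4 is converted with B2pin2, Pd(dppf)Cl2 and KOAc in 1,4-dioxane at 90 °C into methyl 2-[4-methoxy-3-(4,4,5,5-tetramethyl-1,3,2-dioxaborolan-2-yl)phenyl]acetate F10 (Miyaura borylation). Suzuki coupling of F9 with F10 (Pd(OAc)2, SPhos, K3PO4, toluene/H2O, 90 °C) gives 7; the boron now sits on the ring with a single ortho substituent, which is far less prone to protodeboronation.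

Step 9. The acylation of 18 may stay incomplete because the large, polyoxygenated acid ties up the Lewis acid at its carbonyl and ether oxygens, and in the one-pot second stage unreacted triphenol may be formylated. The fallback separates the steps and changes the acylating species; it sets out from 17 and comes back at 21. Acid 17 is converted with oxalyl chloride and catalytic DMF in CH2Cl2 into 2-[4-methoxy-3-[7-methoxy-3-(4-methoxyphenyl)-4-oxo-4H-chromen-8-yl]phenyl]acetyl chloride F12. F12 acylates 1,3,5-trimethoxybenzene F11 (SnCl4, CH2Cl2, 0 °C) to 2-[4-methoxy-3-[7-methoxy-3-(4-methoxyphenyl)-4-oxo-4H-chromen-8-yl]phenyl]-1-(2,4,6-trimethoxyphenyl)ethan-1-one F13. BCl3 (1.1 equiv, CH2Cl2, −78 → 0 °C) cleaves one methyl ether ortho to the ketone to give 1-(2-hydroxy-4,6-dimethoxyphenyl)-2-[4-methoxy-3-[7-methoxy-3-(4-methoxyphenyl)-4-oxo-4H-chromen-8-yl]phenyl]ethan-1-one F14. N,N-Dimethylformamide dimethyl acetal in toluene at 90 °C closes ring C(G) to 8-[5-(5,7-dimethoxy-4-oxo-4H-chromen-3-yl)-2-methoxyphenyl]-7-methoxy-3-(4-methoxyphenyl)-4H-chromen-4-one F15. BBr3 then removes all five methyl groups to give 21.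

## Further compounds

F1 | step 7 | 2-(4-methoxyphenyl)acetic acid | COc1ccc(CC(=O)O)cc1
F2 | step 7 | methyl 2-[3-[2-hydroxy-6-methoxy-3-[2-(4-methoxyphenyl)acetyl]phenyl]-4-methoxyphenyl]acetate | COC(=O)Cc1ccc(OC)c(-c2c(OC)ccc(C(=O)Cc3ccc(OC)cc3)c2O)c1
F3 | step 5 | 1,3-bis(methoxymethoxy)benzene | COCOc1cccc(OCOC)c1
F4 | step 5 | [2,6-bis(methoxymethoxy)phenyl]lithium | [Li]c1c(OCOC)cccc1OCOC
F5 | step 5 | chloro[2,6-bis(methoxymethoxy)phenyl]zinc | Cl[Zn]c1c(OCOC)cccc1OCOC
F6 | step 5 | methyl 2-[3-[2,6-bis(methoxymethoxy)phenyl]-4-methoxyphenyl]acetate | COC(=O)Cc1ccc(OC)c(-c2c(OCOC)cccc2OCOC)c1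
F7 | step 5 | methyl 2-[3-(2,6-dihydroxyphenyl)-4-methoxyphenyl]acetate | COC(=O)Cc1ccc(OC)c(-c2c(O)cccc2O)c1
F8 | step 5 | methyl 2-[3-(2,6-dihydroxy-3-iodophenyl)-4-methoxyphenyl]acetate | COC(=O)Cc1ccc(OC)c(-c2c(O)ccc(I)c2O)c1
F9 | step 3 | 2-iodo-1-methoxy-3-(methoxymethoxy)benzene | COCOc1cccc(OC)c1I
F10 | step 3 | methyl 2-[4-methoxy-3-(4,4,5,5-tetramethyl-1,3,2-dioxaborolan-2-yl)phenyl]acetate | COC(=O)Cc1ccc(OC)c(B2OC(C)(C)C(C)(C)O2)c1
F11 | step 9 | 1,3,5-trimethoxybenzene | COc1cc(OC)cc(OC)c1
F12 | step 9 | 2-[4-methoxy-3-[7-methoxy-3-(4-methoxyphenyl)-4-oxo-4H-chromen-8-yl]phenyl]acetyl chloride | ClC(=O)Cc1ccc(OC)c(-c2c(OC)ccc3c(=O)c(-c4ccc(OC)cc4)coc23)c1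
F13 | step 9 | 2-[4-methoxy-3-[7-methoxy-3-(4-methoxyphenyl)-4-oxo-4H-chromen-8-yl]phenyl]-1-(2,4,6-trimethoxyphenyl)ethan-1-one | COc1cc(OC)c(C(=O)Cc2ccc(OC)c(-c3c(OC)ccc4c(=O)c(-c5ccc(OC)cc5)coc34)c2)c(OC)c1
F14 | step 9 | 1-(2-hydroxy-4,6-dimethoxyphenyl)-2-[4-methoxy-3-[7-methoxy-3-(4-methoxyphenyl)-4-oxo-4H-chromen-8-yl]phenyl]ethan-1-one | COc1cc(O)c(C(=O)Cc2ccc(OC)c(-c3c(OC)ccc4c(=O)c(-c5ccc(OC)cc5)coc34)c2)c(OC)c1
F15 | step 9 | 8-[5-(5,7-dimethoxy-4-oxo-4H-chromen-3-yl)-2-methoxyphenyl]-7-methoxy-3-(4-methoxyphenyl)-4H-chromen-4-one | COc1cc(OC)c2c(=O)c(-c3ccc(OC)c(-c4c(OC)ccc5c(=O)c(-c6ccc(OC)cc6)coc45)c3)coc2c1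
A1 | alternative 1 | 2-(5-bromo-2-methoxyphenyl)-3-(triisopropylsilyloxy)phenol | COc1ccc(Br)cc1-c1c(O)cccc1O[Si](C(C)C)(C(C)C)C(C)C
A2 | alternative 1 | [(5-bromo-2-methoxyphenyl)ethynyloxy]tri(propan-2-yl)silane | COc1ccc(Br)cc1C#CO[Si](C(C)C)(C(C)C)C(C)C
A3 | alternative 1 | cyclobut-2-en-1-one | O=C1C=CC1
A4 | alternative 2 | di-tert-butyl dioxasilepine-bridged 8,3′-biisoflavone trimethyl ether (silicon between O7 of unit D and O4′ of unit G) | O=c1c(-c2ccc(OC)cc2)coc2c3c(ccc12)O[Si](C(C)(C)C)(C(C)(C)C)Oc1ccc(-c2coc4cc(OC)cc(OC)c4c2=O)cc1-3
A5 | alternative 2 | [2-bromo-4-(5,7-dimethoxy-4-oxo-4H-chromen-3-yl)phenoxy]di-tert-butyl[[3-(4-methoxyphenyl)-4-oxo-4H-chromen-7-yl]oxy]silane | O=c1c(-c2ccc(OC)cc2)coc2cc(O[Si](C(C)(C)C)(C(C)(C)C)Oc3ccc(-c4coc5cc(OC)cc(OC)c5c4=O)cc3Br)ccc12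
A6 | alternative 3 | 8-[5-acetyl-2-(tert-butyldimethylsilyloxy)cyclohexa-1,4-dien-1-yl]-7-methoxy-3-(4-methoxyphenyl)-4H-chromen-4-one | CC(=O)C1=CCC(O[Si](C)(C)C(C)(C)C)=C(c2c(OC)ccc3c(=O)c(-c4ccc(OC)cc4)coc23)C1
A7 | alternative 3 | 8-[3-(tert-butyldimethylsilyloxy)buta-1,3-dien-2-yl]-7-methoxy-3-(4-methoxyphenyl)-4H-chromen-4-one | C=C(O[Si](C)(C)C(C)(C)C)C(=C)c1c(OC)ccc2c(=O)c(-c3ccc(OC)cc3)coc12
A8 | alternative 3 | but-3-yn-2-one | CC(=O)C#C
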